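The numbers of this flask stand for no real mixture; the flask was simulated.

The left-handed substrate reacts far faster than the right-handed one at equal concentrations, and these flasks ask how much of that lead survives.

    precatalyst → free catalyst (k1 = 0.0374 s⁻¹, Ea1 = 78.0 kJ mol⁻¹)
    reagent + free catalyst + left-handed substrate → free catalyst + left-handed product (k2 = 1.11 × 10⁵ L² mol⁻² s⁻¹, Ea2 = 14.0 kJ mol⁻¹)
    2 free catalyst → spent catalyst (k3 = 392 L mol⁻¹ s⁻¹, Ea3 = 52.0 kJ mol⁻¹)
    reagent + free catalyst + right-handed substrate → free catalyst + right-handed product (k4 = 3580 L² mol⁻² s⁻¹, Ea4 = 15.0 kJ mol⁻¹)
    (constants at 60 °C)

the same everywhere: left-handed substrate 0.0050 M; reagent 4.00 mM; precatalyst 0.44 mM; right-handed substrate 0.0050 M; time 2.0 min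
- spring: temperature 60 °C
- summer: at 60 °C until 1.0 min, from then on at 90 °C
- dusk: temperature 90 °C

- free catalyst is single-handed; left-handed substrate and right-handed substrate are mirror images of each other, charged as a racemate, each of them at the stated concentration
- a step written with two of one species runs at k times the square of its concentration and takes two of it each time
- the constants hold at 60 °C; other temperatures follow from the activation energies
- an excess is the difference of the two amounts in percent of their sum
- an excess is below zero if the other one leads

* the flask that comes out highest in excess of left-handed product over right-handed product, or "all alike" when all lie within 1.5 percentage points (spring / summer / dusk / all alike)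
* excess of left-handed product over right-handed product at the end, spring
* excess of left-handed product over right-handed product at the end, summer
* excess of left-handed product over right-handed product at the end, dusk

Minutes of the meeting. I proposed carrying one number, the selectivity factor s, the rate constant of the left-handed step over that of the right-handed step, 31.0 at 60 °C. I argued that both steps contain the same c(reagent) and c(free catalyst), so at one temperature ln c(right-handed substrate) moves by one s-th of ln c(left-handed substrate), however the catalyst lives and dies. If a fraction r of the left-handed substrate remains, r to the power one over s of the right-handed substrate remains. The excess is then the lost fraction of left minus the lost fraction of right, over their sum. The activation energies differ by 1.00 kJ mol⁻¹, far less than the barrier of the left-handed step itself, so I proposed keeping s for the hot flasks too.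

I then solved the two ends. At the very start, the excess is s minus one over s plus one, 93.8%. At the far end, if the whole reagent charge went to the left-handed substrate, r would be 0.200. The right-handed substrate would lose 5.06% and the excess would be 88.1%. The two lost fractions add up to 0.851 of one substrate charge, more than the 0.800 that the reagent allows, so this end of the band lies a little low. The band is 5.7 percentage points wide, wider than the margin. My reckoning therefore places each flask inside the band, higher the less left-handed substrate is consumed, and leaves the verdict open.

The forecast's author went further and committed to all alike, with 90% for spring, 90.2% for summer and 91.2% for dusk, on the ground that “heat makes the catalyst die faster, so less reagent is used”.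

The simulation gives all alike, with 90.0% for spring, 90.2% for summer and 91.2% for dusk.

Spring ends with 33% of its left-handed substrate, so the rule has the right-handed substrate losing 3.51% and gives an excess of 90.0%. The neighbour is spring with 0.016 M of reagent, and it keeps 0.017% of its left-handed substrate. The same reckoning has its right-handed substrate losing 24.4%, for an excess of 60.8%. In the simulated neighbour, 76% of the right-handed substrate remains and the excess is 60.8%.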